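**Plan**

1. Cuts (labdane numbering): the O9–benzoyl bond and the silyl groups come off last. The 9α-OH/C7=C8 unit is traced back to an 8α,9α-oxirane on a C6=C7–C8=C9 diene. Then C9–C11 is cut (sp2–sp3 coupling of the decalin with the complete C6 side chain), then C3–C4 (radical closure of ring A), then C10–C1 and C10–CH3 (two enolate alkylations), which leads to (R)-carvone.
2. Forward: ring B is the carvone ring (C=O → C9, C–CH3 → C8/C17, =CH → C7, stereocentre → C5, isopropenyl → C4 with both geminal methyls). C10 is made quaternary, ring A closes from C4 to C3, the side chain is joined at C9, and the C9 oxygen is brought in afterwards.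
3. Enabling feature: C10 bears no hydrogen, so the ring-B enone C7=C8–C9=O can enolise only through C6–H. The dienolate gives a C9 triflate on a flat C6=C7–C8=C9 diene, and C11 is attached in the plane of ring B.
4. Reason for this order: in the target C11 is pseudo-equatorial and cis to the axial C10 methyl, while O9 is pseudo-axial (α). A nucleophile adding to C9=O should come anti to that methyl and give the C9 epimer. An oxidant arriving after the C–C union uses the same bias to place oxygen on the α face. The helpers (OTf, the C6=C7 bond, the oxirane ring) are removed in steps 9 and 11.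
5. Stereochemistry: C5 comes from (R)-carvone; C10 from alkylation anti to the isopropenyl group; C3 from an equatorial C–O bond in the chair-like closure; C8/C9 from α-face epoxidation (the C9–O bond is never broken again); C13=C14 (E) from syn-carbocupration.

Key step: step 9

Remark: labdane numbering is used throughout (ring A C1–C5 and C10, ring B C5–C10, side chain C11–C16, C17 = methyl on C8); β is the face of the C10 methyl, α the opposite face.

**Route**

Step 1
Reactants: 1 (R)-(−)-carvone
Product: 3 trans-6-methylcarvone, via lithium enolate 2 (not isolated)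
Conditions: LDA, THF, −78 °C; MeI, −78 → 0 °C
Reagents that add atoms: iodomethane, CI
Why: Kinetic α′-deprotonation of the cross-conjugated enone followed by SN2 methylation (enolate alkylation) should give 3; the new centre is flattened again in step 2, so its configuration does not matter.

Step 2
Reactants: 3 trans-6-methylcarvone
Product: 5 6-methyl-6-propargylcarvone (propargyl trans to isopropenyl), via lithium enolate 4 (not isolated)
Conditions: LDA, THF/DMPU, −78 °C; propargyl bromide, −78 → −20 °C
Reagents that add atoms: propargyl bromide, C#CCBr
Why: Enolate alkylation of the fully substituted α′-enolate: allylic strain with the C10 methyl holds the C5 isopropenyl group pseudo-axial, so the bromide should enter from the opposite face and place C1 trans and the methyl cis to C4, as a trans-decalin with an axial β C10 methyl requires.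

Step 3
Reactants: 5 6-methyl-6-propargylcarvone
Product: 7 keto aldehyde (C10 arm CH2CH2CHO), via alkenylborane 6 (not isolated)
Conditions: Cy2BH, THF, 0 °C; Me3NO, 0 °C → rt; H2O
Reagents that add atoms: trimethylamine N-oxide, C[N+](C)(C)[O-]
Why: Hydroboration–oxidation of a terminal alkyne: the bulky dialkylborane adds far faster to the alkyne (boron to the terminal carbon C3) than to the 1,1-disubstituted alkene or the hindered enone, and the amine oxide oxidises the C–B bonds without the nucleophilic peroxide that would epoxidise the enone.

Step 4
Reactants: 7 keto aldehyde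
Product: 8 3β-hydroxy trans-decalin enone
Conditions: Fe(acac)3 (cat.), PhSiH3, EtOH, 60 °C, Ar
Reagents that add atoms: none
Why: Metal-hydride hydrogen-atom transfer to the electron-rich 1,1-disubstituted alkene gives the tertiary C4 radical, which should add 6-exo to the C3 aldehyde (HAT-initiated alkene–carbonyl radical cyclisation) through a chair with the C3–O bond equatorial, giving the 3β-alcohol, while the trans ring fusion follows from the trans C1/C4 arrangement set in step 2.

Step 5
Reactants: 8 3β-hydroxy trans-decalin enone
Product: 9 3β-triethylsilyloxy enone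
Conditions: TESCl, imidazole, DMAP (cat.), DMF, rt
Reagents that add atoms: chlorotriethylsilane, CC[Si](Cl)(CC)CC
Why: Standard silylation of a secondary alcohol; the triethylsilyl ether next to the gem-dimethyl group is shielded enough for steps 6–12 and remains fluoride-labile.

Step 6
Reactants: 9 3β-triethylsilyloxy enone
Product: 11 C9 dienyl triflate, via potassium dienolate 10 (not isolated)
Conditions: KHMDS, THF, −78 °C; N-(5-chloro-2-pyridyl)bis(trifluoromethanesulfonimide), −78 → 0 °C
Reagents that add atoms: N-(5-chloro-2-pyridyl)bis(trifluoromethanesulfonimide), O=S(=O)(N(c1ccc(Cl)cn1)S(=O)(=O)C(F)(F)F)C(F)(F)F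
Why: Because C10 is quaternary the base can only remove the γ-proton at C6, and O-sulfonylation of the extended dienolate (enol triflate formation) gives the 2-triflyloxy-1,3-diene without touching a stereocentre.

Step 7
Reactants: 12 but-2-ynoic acid; 13 2-(trimethylsilyl)ethanol
Product: 14 2-(trimethylsilyl)ethyl but-2-ynoate
Conditions: DCC, DMAP (cat.), CH2Cl2, 0 °C → rt
Reagents that add atoms: none
Why: Steglich esterification under neutral conditions; this ester is chosen because fluoride removes it in step 13 without acid or hydroxide.

Step 8
Reactants: 14 2-(trimethylsilyl)ethyl but-2-ynoate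
Product: 16 2-(trimethylsilyl)ethyl (2E)-3-methylpenta-2,4-dienoate, via alkenylcopper adduct 15 (not isolated)
Conditions: CH2=CHMgBr, CuBr·SMe2, THF, −78 °C; 14, −78 °C; sat. aq NH4Cl at −78 °C
Reagents that add atoms: vinylmagnesium bromide, C=C[Mg]Br
Why: syn-Carbocupration of a 2-alkynoate puts the vinyl group and copper on the same side, and protonation with retention at −78 °C, before the adduct can equilibrate through its allenolate, leaves C12 trans to the ester, which is the E geometry of C13=C14.

Step 9
Reactants: 16 2-(trimethylsilyl)ethyl (2E)-3-methylpenta-2,4-dienoate; 11 C9 dienyl triflate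
Product: 18 2-(trimethylsilyl)ethyl 3β-(triethylsilyloxy)labda-6,8,13E-trien-15-oate, via alkylborane 17 (not isolated)
Conditions: 16, 9-BBN-H, THF, 0 °C → rt; then 11, PdCl2(dppf) (cat.), AsPh3 (cat.), Cs2CO3, DMF/H2O, rt → 50 °C
Reagents that add atoms: none
Why: 9-BBN-H adds to the terminal vinyl group of 16 with boron on C11, and the B-alkyl borane 17 then enters a B-alkyl Suzuki–Miyaura coupling in which Pd(0) inserts into the C9–OTf bond of 11, the base-activated borane hands over its primary C11 alkyl group and reductive elimination forges C9–C11. The closest known reaction type is the alkyl-9-BBN coupling of cyclohexenyl and cyclohexadienyl triflates that are flanked by a quaternary carbon and a vinylic methyl group (2,6,6-trimethylcyclohexenyl type). No ring is closed and no stereocentre is formed, and this is the point of the design: C9 stays trigonal, C11 is attached in the plane of ring B, and the axial C10 methyl, which would send any nucleophile to the α face of a C9 carbonyl and so give the C9 epimer, is left to direct the oxygen transfer of step 10 instead. The step needs hydroboration of the monosubstituted C11=C12 bond in preference to the trisubstituted, ester-deactivated C13=C14 bond, which the sterics and electronics of 16 secure, and it needs the E-enoate to remain a spectator, which the mild base allows. It also needs reductive elimination to outrun β-hydride elimination of the C11–Pd alkyl, for which the wide bite angle of dppf is chosen. The product holds all twenty skeletal carbons, and its surplus C6=C7 bond is the handle that lets step 11 cut the C8–O bond reductively.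

Step 10
Reactants: 18 triene ester
Product: 19 8α,9α-epoxy-6,13E-diene ester (vinyl oxirane)
Conditions: DMDO (acetone solution, 1 equiv), CH2Cl2, −40 °C
Reagents that add atoms: dimethyldioxirane, CC1(C)OO1
Why: Electrophilic epoxidation picks the tetrasubstituted, most electron-rich C8=C9 bond over the disubstituted C6=C7 bond and the electron-poor enoate, and the axial C10 methyl shields the β face, so oxygen should arrive from the α face and set C9 (O α, C11 β) and C8 together.

Step 11
Reactants: 19 vinyl oxirane
Product: 20 9α-hydroxy-7,13E-diene ester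
Conditions: SmI2, THF/MeOH, −78 °C
Reagents that add atoms: none
Why: Samarium diiodide reduction of a vinyl oxirane: two single-electron transfers cleave the allylic C8–O bond, which is aligned with the C6=C7 π system, and the allylsamarium is protonated at the remote, less substituted C6 to give the C7=C8 allylic alcohol, the C9–O bond and hence the C9 configuration being untouched.

Step 12
Reactants: 20 9α-hydroxy-7,13E-diene ester
Product: 22 9α-benzoate, via potassium alkoxide 21 (not isolated)
Conditions: KHMDS (1 equiv), THF, −78 °C; BzCl, −78 → 0 °C
Reagents that add atoms: benzoyl chloride, O=C(Cl)c1ccccc1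
Why: O-Acylation of a preformed potassium alkoxide with an acid chloride is the usual answer to an unreactive tertiary alcohol; the pseudo-axial oxygen lies on the open α face, and the alcohol is far more acidic than the γ-protons of the enoate, so one equivalent of base is selective.

Step 13
Reactants: 22 9α-benzoate
Product: 23 (13E)-9α-benzoyloxy-3β-hydroxylabda-7,13-dien-15-oic acid (target)
Conditions: TBAF, THF, 0 °C → rt; aq NH4Cl
Reagents that add atoms: none
Why: Fluoride cleaves the Si–O bond at C3 and triggers β-elimination of the 2-(trimethylsilyl)ethyl ester (loss of ethene) in one operation, conditions under which the hindered tertiary benzoate, both alkenes and all stereocentres should persist.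

**Compound list**

1 | (R)-(−)-carvone | CC1=CC[C@@H](C(C)=C)CC1=O | starting material
2 | lithium α′-enolate of carvone | CC1=CC[C@@H](C(C)=C)C=C1[O-].[Li+] | intermediate
3 | trans-6-methylcarvone (methyl trans to isopropenyl; the C6 epimer is equally usable) | CC1=CC[C@@H](C(C)=C)[C@H](C)C1=O | intermediate
4 | lithium enolate of 6-methylcarvone | CC1=CC[C@@H](C(C)=C)C(C)=C1[O-].[Li+] | intermediate
5 | 6-methyl-6-propargylcarvone (propargyl trans, methyl cis to the isopropenyl group) | CC1=CC[C@@H](C(C)=C)[C@](C)(CC#C)C1=O | intermediate
6 | (E)-alkenyl(dicyclohexyl)borane from 5 | CC1=CC[C@@H](C(C)=C)[C@](C)(C/C=C/B(C2CCCCC2)C2CCCCC2)C1=O | intermediate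
7 | keto aldehyde, 6-methyl-6-(3-oxopropyl)carvone | CC1=CC[C@@H](C(C)=C)[C@](C)(CCC=O)C1=O | intermediate
8 | (4aS,6S,8aS)-6-hydroxy-2,5,5,8a-tetramethyl-4a,5,6,7,8,8a-hexahydronaphthalen-1(4H)-one (3β-OH, 5α-H, 10β-CH3) | CC1=CC[C@H]2C(C)(C)[C@@H](O)CC[C@]2(C)C1=O | intermediate
9 | 3β-triethylsilyl ether of 8 | CC1=CC[C@H]2C(C)(C)[C@@H](O[Si](CC)(CC)CC)CC[C@]2(C)C1=O | intermediate
10 | potassium C6=C7–C8=C9 dienolate of 9 | CC=1C=C[C@H]2C(C)(C)[C@@H](O[Si](CC)(CC)CC)CC[C@]2(C)C=1[O-].[K+] | intermediate
11 | C9 dienyl triflate (C6=C7–C8=C9–OTf) | CC=1C=C[C@H]2C(C)(C)[C@@H](O[Si](CC)(CC)CC)CC[C@]2(C)C=1OS(=O)(=O)C(F)(F)F | intermediate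
12 | but-2-ynoic acid | CC#CC(=O)O | starting material
13 | 2-(trimethylsilyl)ethanol | C[Si](C)(C)CCO | starting material
14 | 2-(trimethylsilyl)ethyl but-2-ynoate | CC#CC(=O)OCC[Si](C)(C)C | intermediate
15 | α-cuprio dienoate (vinyl and copper cis) | C=C/C(C)=C(\[Cu])C(=O)OCC[Si](C)(C)C | intermediate
16 | 2-(trimethylsilyl)ethyl (2E)-3-methylpenta-2,4-dienoate | C=C/C(C)=C/C(=O)OCC[Si](C)(C)C | intermediate
17 | B-alkyl-9-BBN, boron on C11 | C[Si](C)(C)CCOC(=O)/C=C(C)/CCB1C2CCCC1CCC2 | intermediate
18 | 2-(trimethylsilyl)ethyl 3β-(triethylsilyloxy)labda-6,8,13E-trien-15-oate | CC=1C=C[C@H]2C(C)(C)[C@@H](O[Si](CC)(CC)CC)CC[C@]2(C)C=1CC/C(C)=C/C(=O)OCC[Si](C)(C)C | intermediate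
19 | 2-(trimethylsilyl)ethyl 8α,9α-epoxy-3β-(triethylsilyloxy)labda-6,13E-dien-15-oate | C[C@@]12C=C[C@H]3C(C)(C)[C@@H](O[Si](CC)(CC)CC)CC[C@]3(C)[C@]1(CC/C(C)=C/C(=O)OCC[Si](C)(C)C)O2 | intermediate
20 | 2-(trimethylsilyl)ethyl 9α-hydroxy-3β-(triethylsilyloxy)labda-7,13E-dien-15-oate | CC1=CC[C@H]2C(C)(C)[C@@H](O[Si](CC)(CC)CC)CC[C@]2(C)[C@]1(CC/C(C)=C/C(=O)OCC[Si](C)(C)C)O | intermediate
21 | potassium 9α-alkoxide of 20 | CC1=CC[C@H]2C(C)(C)[C@@H](O[Si](CC)(CC)CC)CC[C@]2(C)[C@]1(CC/C(C)=C/C(=O)OCC[Si](C)(C)C)[O-].[K+] | intermediate
22 | 2-(trimethylsilyl)ethyl 9α-benzoyloxy-3β-(triethylsilyloxy)labda-7,13E-dien-15-oate | CC1=CC[C@H]2C(C)(C)[C@@H](O[Si](CC)(CC)CC)CC[C@]2(C)[C@]1(CC/C(C)=C/C(=O)OCC[Si](C)(C)C)OC(=O)c1ccccc1 | intermediate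
23 | (13E)-9α-benzoyloxy-3β-hydroxylabda-7,13-dien-15-oic acid | CC1=CC[C@H]2C(C)(C)[C@@H](O)CC[C@]2(C)[C@]1(CC/C(C)=C/C(=O)O)OC(=O)c1ccccc1 | target

**Step count**

Total steps: 13. Longest linear sequence: 11 (steps 1–6 and 9–13).

**Steps most likely to fail**

Step 9. Oxidative addition and transmetalation at C9 may be slow, because C9 is wedged between the quaternary C10 and the C8 methyl. Hydrolysis of the triflate back to the enone, and protodeboronation or β-hydride elimination of the alkyl partner, could then take over. The fallback sets out from enone 9 and comes back at triene ester 18. Cerium-modified [2-(2-methyl-1,3-dioxolan-2-yl)ethyl]magnesium bromide adds 1,2 to the C9 carbonyl and gives the tertiary allylic alcohol F1, whose C9 configuration is irrelevant. 2,4-Dinitrobenzenesulfenyl chloride and Et3N in hot 1,2-dichloroethane carry it through sulfenate formation, a [2,3] shift to the C7 sulfoxide and syn elimination with a C6 hydrogen (a 1,4-dehydration) to the diene ketal F2. PPTS in wet acetone frees the methyl ketone F3. A Horner–Wadsworth–Emmons reaction with 2-(trimethylsilyl)ethyl diethylphosphonoacetate and NaH gives 18 after removal of the Z isomer.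

Step 4. Addition of the tertiary C4 radical to the aldehyde is reversible through β-scission of the alkoxy radical. Plain hydrogenation of the isopropenyl group may therefore win, and facial selectivity at C3 may be poor. The fallback sets out from keto aldehyde 7 and comes back at 8. Dry HCl in CH2Cl2 at 0 °C adds in the Markovnikov sense to the isopropenyl group and gives the tertiary chloride F4. CrCl2 with catalytic cobalt phthalocyanine in DMF turns the C–Cl bond into a tertiary alkylchromium(III) species, which adds irreversibly and chemoselectively to the aldehyde (Nozaki–Hiyama-type alkylchromium addition).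

Step 12. Acylation of the hindered tertiary alkoxide may be sluggish, which would leave time for intramolecular oxa-Michael addition of O9 to C13 or for γ-deprotonation of the enoate. The fallback sets out from vinyl oxirane 19 and comes back at 22, by-passing alcohol 20. Benzoyl bromide in CH2Cl2 at −78 °C acylates the exposed oxirane oxygen, the allylic C8–O bond opens and bromide is taken up at C6 (acyl halide opening of an epoxide in the SN2′ sense). This gives the bromo benzoate F5, in which the benzoate already sits on O9. Bu3SnH with Et3B/air then replaces bromine by hydrogen through the allyl radical, which should abstract hydrogen at the less hindered C6.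

**Further compounds**

F1 | step 9 | tertiary allylic alcohol from 1,2-addition (9β-OH, 9α-alkyl expected) | CC1=CC[C@H]2C(C)(C)[C@@H](O[Si](CC)(CC)CC)CC[C@]2(C)[C@]1(O)CCC3(C)OCCO3
F2 | step 9 | C6=C7–C8=C9 diene with the dioxolane-protected side chain | CC=1C=C[C@H]2C(C)(C)[C@@H](O[Si](CC)(CC)CC)CC[C@]2(C)C=1CCC3(C)OCCO3
F3 | step 9 | diene methyl ketone (C13 ketone) | CC=1C=C[C@H]2C(C)(C)[C@@H](O[Si](CC)(CC)CC)CC[C@]2(C)C=1CCC(C)=O
F4 | step 4 | tertiary chloride (hydrochloride of 7) | CC1=CC[C@@H](C(C)(C)Cl)[C@](C)(CCC=O)C1=O
F5 | step 12 | 6-bromo-9α-benzoyloxy-7-ene (C6 epimers, centre removed in the next operation) | CC1=CC(Br)[C@H]2C(C)(C)[C@@H](O[Si](CC)(CC)CC)CC[C@]2(C)[C@]1(CC/C(C)=C/C(=O)OCC[Si](C)(C)C)OC(=O)c1ccccc1
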